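The flavanone is disconnected at the C2–C3 bond of ring C. C2 is a benzylic carbon bound to O1 and C3 lies alpha to the C4 ketone, so a plain O1-benzyl ether and a C3 keto-carbenoid are the two ends. Because ring A is a phloroglucinol, the precursor is the symmetric 2,4,6-tris(benzyloxy)phenyl diazomethyl ketone: enantioselective rhodium-carbenoid C–H insertion into either equivalent ortho O-benzyl group closes ring C, sets C2 and leaves O5 and O7 benzyl-protected in one operation. The C8 2-hydroxybenzyl group and the C6 chain of four hydroxybenzyl units, built by iterative tosylhydrazone–boronic acid couplings, are then attached by Friedel–Crafts benzylations.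

Key step: step 3

Assumption: the enantiomer of the catalyst Rh2(PTTL)4 that gives the (2S) product in step 3 is fixed in a first screen, and the route is written for it.

Remark: the four aryl rings of the C6 side chain are called units 1 to 4, counted outward from C6.

Step 1
Reactants: 1 1-[2,4-bis(benzyloxy)-6-hydroxyphenyl]ethanone; 2 benzyl bromide
Product: 3 1-[2,4,6-tris(benzyloxy)phenyl]ethanone
Conditions: BnBr (1.3 equiv), K2CO3 (2 equiv), DMF, 80 °C
Reagents that add atoms: none
Why: Williamson etherification (SN2 of the phenoxide on benzyl bromide) of the one free, ketone-chelated hydroxyl should give the symmetric tribenzyl ether; DMF and heat overcome the hydrogen bond that makes this phenol sluggish.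

Step 2
Reactants: 3 1-[2,4,6-tris(benzyloxy)phenyl]ethanone
Product: 5 2-diazo-1-[2,4,6-tris(benzyloxy)phenyl]ethanone, via trifluoroacetyl diketone 4 (not isolated)
Conditions: LiN(SiMe3)2, THF, −78 °C, then CF3CO2CH2CF3, aq. HCl work-up; then 4-acetamidobenzenesulfonyl azide, Et3N, H2O (1 equiv), MeCN, rt
Reagents that add atoms: 4-acetamidobenzenesulfonyl azide, CC(=O)Nc1ccc(cc1)S(=O)(=O)N=[N+]=[N-] (the two diazo nitrogens); 2,2,2-trifluoroethyl trifluoroacetate, O=C(OCC(F)(F)F)C(F)(F)F (its CF3CO group is present only in 4)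
Why: Detrifluoroacetylative (Regitz-type deacylative) diazo transfer: the lithium enolate is C-trifluoroacetylated to 4, whose activated methylene accepts the diazo group from the sulfonyl azide while the trifluoroacetyl group leaves as the N-acyl sulfonamide; benzyl ethers are inert to all reagents.

Step 3
Reactants: 5 2-diazo-1-[2,4,6-tris(benzyloxy)phenyl]ethanone
Product: 6 (2S)-5,7-bis(benzyloxy)-2-phenylchroman-4-one
Conditions: Rh2(PTTL)4 (2 mol%, one enantiomer, chosen for the 2S product), CH2Cl2, 0 °C, slow addition of 5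
Reagents that add atoms: none
Why: Rh2(PTTL)4, a chiral divalent-rhodium carboxylate, expels N2 from 5 to give an electrophilic keto-carbenoid at the future C3, which inserts in a concerted, asynchronous, hydride-transfer-like three-centre step into one benzylic C–H bond of an ortho O–CH2Ph group, forming the C3–C2 bond and passing that hydrogen to C3. The closest known reaction type is the divalent-rhodium-carboxylate-catalysed intramolecular C–H insertion of 2-alkoxyaryl diazoketones next to the ether oxygen, which gives 2-substituted chroman-4-ones, together with the Rh2(PTTL)4-catalysed enantioselective insertion into benzyl ether C–H bonds. Ring C closes in the 1,6-insertion mode through a six-membered transition state (C3, C4, C4a, C8a, O1, C2); the 1,5-position is the oxygen itself, so no five-membered C–H insertion can compete. The C2 stereocentre is set by catalyst control, the chiral phthalimido-carboxylate pocket selecting one of the two enantiotopic benzylic hydrogens; the two ortho O-benzyl groups are symmetry-equivalent, so there is no regiochemical question, and the para O-benzyl group is out of reach. The step needs C–H insertion to beat attack of the ether oxygen on the carbenoid (oxonium ylide, then 1,2-benzyl shift to a 2-benzylbenzofuran-3-one) and carbene dimerisation; the first is favoured by the low basicity of an aryl ether oxygen conjugated to the acyl-substituted ring and by the double activation of the C–H bond by oxygen and phenyl, the second is suppressed by slow addition.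

Step 4
Reactants: 6 (2S)-5,7-bis(benzyloxy)-2-phenylchroman-4-one; 7 [2-(benzyloxy)phenyl]methanol
Product: 8 (2S)-5,7-bis(benzyloxy)-8-[2-(benzyloxy)benzyl]-2-phenylchroman-4-one
Conditions: 7 (1.3 equiv, slow addition), Sc(OTf)3 (10 mol%), MeNO2, 40 °C
Reagents that add atoms: none
Why: Lewis-acid-catalysed Friedel–Crafts benzylation: Sc(OTf)3 ionises 7 to the ortho-alkoxy-stabilised benzylic cation, which should attack ring A at C8 (flanked by the tied-back ring oxygen O1 and one benzyloxy group) in preference to C6 (buried between two freely rotating benzyloxy groups), in line with the C8 preference of 5,7-dialkoxyflavonoids toward electrophiles; the mild catalytic acid should leave the benzyl ethers and C2 untouched.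

Step 5
Reactants: 8 (2S)-5,7-bis(benzyloxy)-8-[2-(benzyloxy)benzyl]-2-phenylchroman-4-one
Product: 9 (2S)-5,7-dihydroxy-8-(2-hydroxybenzyl)-2-phenylchroman-4-one (chamanetin)
Conditions: H2 (1 atm), 10% Pd/C, EtOAc–MeOH, rt
Reagents that add atoms: none
Why: Catalytic hydrogenolysis of the three aryl benzyl ethers under neutral conditions; the cyclic benzylic C2–O1 bond, the diarylmethane link and the hydrogen-bonded C4 ketone are expected to react much more slowly, and C2 cannot epimerise without base.

Step 6
Reactants: 10 2-methoxybenzaldehyde; 11 (3-formyl-4-methoxyphenyl)boronic acid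
Product: 13 2-methoxy-5-(2-methoxybenzyl)benzaldehyde, via tosylhydrazone 12 (not isolated)
Conditions: TsNHNH2 (1.0 equiv), 1,4-dioxane, 80 °C; then 11 (1.5 equiv), K2CO3 (2 equiv), 110 °C
Reagents that add atoms: 4-methylbenzenesulfonohydrazide, Cc1ccc(cc1)S(=O)(=O)NN (its atoms are present only in 12)
Why: Barluenga reductive coupling: condensation gives N-tosylhydrazone 12, K2CO3 triggers Bamford–Stevens loss of sulfinate, the diazo carbon takes up the aryl group of 11 from boron with loss of N2 and the benzylic boronic acid is protodeboronated, so the former formyl carbon of 10 becomes the CH2 between unit 4 and unit 3 (para to the methoxy group of unit 3); the electron-rich formyl group of 11 should be spared because boron captures the diazo intermediate far faster.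

Step 7
Reactants: 13 2-methoxy-5-(2-methoxybenzyl)benzaldehyde; 11 (3-formyl-4-methoxyphenyl)boronic acid
Product: 15 2-methoxy-5-[2-methoxy-5-(2-methoxybenzyl)benzyl]benzaldehyde, via tosylhydrazone 14 (not isolated)
Conditions: TsNHNH2 (1.0 equiv), 1,4-dioxane, 80 °C; then 11 (1.5 equiv), K2CO3 (2 equiv), 110 °C
Reagents that add atoms: 4-methylbenzenesulfonohydrazide, Cc1ccc(cc1)S(=O)(=O)NN (its atoms are present only in 14)
Why: The same Barluenga reductive coupling on the formyl group of 13 appends unit 2, again through the carbon para to its methoxy group, and returns a new formyl group for the next cycle.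

Step 8
Reactants: 15 2-methoxy-5-[2-methoxy-5-(2-methoxybenzyl)benzyl]benzaldehyde; 11 (3-formyl-4-methoxyphenyl)boronic acid
Product: 17 2-methoxy-5-{2-methoxy-5-[2-methoxy-5-(2-methoxybenzyl)benzyl]benzyl}benzaldehyde, via tosylhydrazone 16 (not isolated)
Conditions: TsNHNH2 (1.0 equiv), 1,4-dioxane, 80 °C; then 11 (1.5 equiv), K2CO3 (2 equiv), 110 °C
Reagents that add atoms: 4-methylbenzenesulfonohydrazide, Cc1ccc(cc1)S(=O)(=O)NN (its atoms are present only in 16)
Why: Third Barluenga reductive coupling; it appends unit 1, whose formyl carbon is the future C6-bound methylene.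

Step 9
Reactants: 17 2-methoxy-5-{2-methoxy-5-[2-methoxy-5-(2-methoxybenzyl)benzyl]benzyl}benzaldehyde
Product: 18 2-hydroxy-5-{2-hydroxy-5-[2-hydroxy-5-(2-hydroxybenzyl)benzyl]benzyl}benzaldehyde
Conditions: BBr3 (6 equiv), CH2Cl2, −78 °C to rt; then H2O
Reagents that add atoms: none
Why: Lewis-acid ether cleavage: BBr3 complexes each methoxy oxygen and bromide dealkylates it by SN2 to the aryloxyborane, which is hydrolysed on work-up; the diarylmethane links are inert and the aldehyde is returned by the aqueous work-up.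

Step 10
Reactants: 18 2-hydroxy-5-{2-hydroxy-5-[2-hydroxy-5-(2-hydroxybenzyl)benzyl]benzyl}benzaldehyde
Product: 19 4-{2-hydroxy-5-[2-hydroxy-5-(2-hydroxybenzyl)benzyl]benzyl}-2-(hydroxymethyl)phenol
Conditions: NaBH4, THF–MeOH, 0 °C; aq. NH4Cl work-up
Reagents that add atoms: none
Why: Hydride reduction of the salicylaldehyde-type formyl group to the 2-hydroxybenzylic alcohol; the neutral to weakly acidic work-up avoids premature o-quinone methide formation.

Step 11
Reactants: 9 (2S)-5,7-dihydroxy-8-(2-hydroxybenzyl)-2-phenylchroman-4-one (chamanetin); 19 4-{2-hydroxy-5-[2-hydroxy-5-(2-hydroxybenzyl)benzyl]benzyl}-2-(hydroxymethyl)phenol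
Product: 20 sarmentosumin C
Conditions: ZnCl2 (2 equiv), 1,4-dioxane, 50 °C, slow addition of 19 to 9 (1.5 equiv)
Reagents that add atoms: none
Why: ZnCl2-mediated Friedel–Crafts hydroxybenzylation: the 2-hydroxybenzylic alcohol of 19 is ionised to a zinc-bound o-quinone methide (benzylic cation) that is attacked by C6, the only free position of the phloroglucinol-type ring A and the most nucleophilic arene carbon present, as known for the hydroxybenzylation of 5,7-dihydroxyflavanones; C2 is not involved and should keep its configuration under these non-basic conditions.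

Compound list

1 | 1-[2,4-bis(benzyloxy)-6-hydroxyphenyl]ethanone | CC(=O)c1c(O)cc(OCc2ccccc2)cc1OCc1ccccc1 | starting material
2 | benzyl bromide | BrCc1ccccc1 | starting material
3 | 1-[2,4,6-tris(benzyloxy)phenyl]ethanone | CC(=O)c1c(OCc2ccccc2)cc(OCc2ccccc2)cc1OCc1ccccc1 | intermediate
4 | 4,4,4-trifluoro-1-[2,4,6-tris(benzyloxy)phenyl]butane-1,3-dione | O=C(CC(=O)C(F)(F)F)c1c(OCc2ccccc2)cc(OCc2ccccc2)cc1OCc1ccccc1 | intermediate
5 | 2-diazo-1-[2,4,6-tris(benzyloxy)phenyl]ethanone | [N-]=[N+]=CC(=O)c1c(OCc2ccccc2)cc(OCc2ccccc2)cc1OCc1ccccc1 | intermediate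
6 | (2S)-5,7-bis(benzyloxy)-2-phenylchroman-4-one | O=C1C[C@@H](c2ccccc2)Oc2cc(OCc3ccccc3)cc(OCc3ccccc3)c21 | intermediate
7 | [2-(benzyloxy)phenyl]methanol | OCc1ccccc1OCc1ccccc1 | starting material
8 | (2S)-5,7-bis(benzyloxy)-8-[2-(benzyloxy)benzyl]-2-phenylchroman-4-one | O=C1C[C@@H](c2ccccc2)Oc2c(Cc3ccccc3OCc3ccccc3)c(OCc3ccccc3)cc(OCc3ccccc3)c21 | intermediate
9 | (2S)-5,7-dihydroxy-8-(2-hydroxybenzyl)-2-phenylchroman-4-one (chamanetin) | O=C1C[C@@H](c2ccccc2)Oc2c(Cc3ccccc3O)c(O)cc(O)c21 | intermediate
10 | 2-methoxybenzaldehyde | COc1ccccc1C=O | starting material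
11 | (3-formyl-4-methoxyphenyl)boronic acid | COc1ccc(cc1C=O)B(O)O | starting material
12 | N'-[(E)-(2-methoxyphenyl)methylidene]-4-methylbenzenesulfonohydrazide | COc1ccccc1/C=N/NS(=O)(=O)c1ccc(C)cc1 | intermediate
13 | 2-methoxy-5-(2-methoxybenzyl)benzaldehyde | COc1ccccc1Cc1ccc(OC)c(C=O)c1 | intermediate
14 | N-tosylhydrazone (E) of 13 | COc1ccccc1Cc1ccc(OC)c(/C=N/NS(=O)(=O)c2ccc(C)cc2)c1 | intermediate
15 | 2-methoxy-5-[2-methoxy-5-(2-methoxybenzyl)benzyl]benzaldehyde | COc1ccccc1Cc1ccc(OC)c(Cc2ccc(OC)c(C=O)c2)c1 | intermediate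
16 | N-tosylhydrazone (E) of 15 | COc1ccccc1Cc1ccc(OC)c(Cc2ccc(OC)c(/C=N/NS(=O)(=O)c3ccc(C)cc3)c2)c1 | intermediate
17 | 2-methoxy-5-{2-methoxy-5-[2-methoxy-5-(2-methoxybenzyl)benzyl]benzyl}benzaldehyde | COc1ccccc1Cc1ccc(OC)c(Cc2ccc(OC)c(Cc3ccc(OC)c(C=O)c3)c2)c1 | intermediate
18 | 2-hydroxy-5-{2-hydroxy-5-[2-hydroxy-5-(2-hydroxybenzyl)benzyl]benzyl}benzaldehyde | Oc1ccccc1Cc1ccc(O)c(Cc2ccc(O)c(Cc3ccc(O)c(C=O)c3)c2)c1 | intermediate
19 | 4-{2-hydroxy-5-[2-hydroxy-5-(2-hydroxybenzyl)benzyl]benzyl}-2-(hydroxymethyl)phenol | Oc1ccccc1Cc1ccc(O)c(Cc2ccc(O)c(Cc3ccc(O)c(CO)c3)c2)c1 | intermediate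
20 | sarmentosumin C, (2S)-5,7-dihydroxy-8-(2-hydroxybenzyl)-6-{2-hydroxy-5-[2-hydroxy-5-[2-hydroxy-5-(2-hydroxybenzyl)benzyl]benzyl]benzyl}-2-phenylchroman-4-one | O=C1C[C@@H](c2ccccc2)Oc2c(Cc3ccccc3O)c(O)c(Cc3cc(Cc4cc(Cc5cc(Cc6ccccc6O)ccc5O)ccc4O)ccc3O)c(O)c21 | target

Total step count: 11.
Longest linear sequence: 6 steps (steps 1, 2, 3, 4, 5, 11; the side-chain branch, steps 6 to 11, is equally long).

Steps most likely to fail

1. Step 3. The ether oxygen may capture the carbenoid faster than the C–H bond inserts (oxonium ylide formation followed by a 1,2-benzyl shift), or the catalyst may discriminate the two enantiotopic benzylic hydrogens poorly. The fallback sets out from 1 and returns at 6, and still closes ring C at C2–C3, now as an alkene. Benzoylation of the free phenol of 1 (BzCl, pyridine) gives 2-acetyl-3,5-bis(benzyloxy)phenyl benzoate F1, and alpha-bromination with CuBr2 (EtOAc–CHCl3, reflux) gives 3,5-bis(benzyloxy)-2-(bromoacetyl)phenyl benzoate F2. PPh3 (toluene, rt) gives {2-[2-(benzoyloxy)-4,6-bis(benzyloxy)phenyl]-2-oxoethyl}triphenylphosphonium bromide F3. K2CO3 in refluxing toluene forms the keto-stabilised ylide 3,5-bis(benzyloxy)-2-[(triphenylphosphoranylidene)acetyl]phenyl benzoate F4, which undergoes intramolecular Wittig olefination of the ester carbonyl to 5,7-bis(benzyloxy)-2-phenyl-4H-chromen-4-one F5. Enantioselective hydrogenation with a chiral ruthenium N-heterocyclic carbene catalyst (made from [Ru(cod)(2-methylallyl)2], a chiral imidazolinium tetrafluoroborate and KOtBu, under H2) should give (2S,4S)-5,7-bis(benzyloxy)-2-phenylchroman-4-ol F6. Dess–Martin oxidation of its C4 alcohol returns 6.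

2. Step 4. The benzylic cation may discriminate poorly between C8 and C6, or the Lewis acid may remove the chelated 5-O-benzyl group and so redirect substitution. The fallback sets out from 6 and returns at 8. Iodination with N-iodosuccinimide (cat. CF3CO2H, MeCN, rt), a halogenation that is C8-selective for 5,7-dialkoxyflavonoids and whose isomers can be separated and assigned at this stage, gives (2S)-5,7-bis(benzyloxy)-8-iodo-2-phenylchroman-4-one F7. Commercial 2-(benzyloxy)benzyl bromide is converted with Zn dust and LiCl in THF into [2-(benzyloxy)benzyl]zinc bromide F8. Negishi coupling of F7 with F8 (Pd(OAc)2, SPhos, THF, 50 °C) gives 8 without any acid.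

3. Step 11. The unprotected alcohol 19 may condense with itself through its own phenol rings, the cation may attack phenolic rings other than ring A, or hydroxybenzyl groups may scramble under the Lewis acid. The fallback sets out from 17, uses 9 unchanged, and returns at 20. NaBH4 (THF–MeOH, 0 °C) reduces 17 to (2-methoxy-5-{2-methoxy-5-[2-methoxy-5-(2-methoxybenzyl)benzyl]benzyl}phenyl)methanol F9, which has no free phenol and cannot form an o-quinone methide. Sc(OTf)3-catalysed Friedel–Crafts benzylation of 9 with F9 (MeNO2, 40 °C) gives the tetra-O-methyl ether of sarmentosumin C F10. Demethylation with BBr3 (CH2Cl2, −78 °C to 0 °C) gives 20.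

Further compounds

F1 | step 3 | 2-acetyl-3,5-bis(benzyloxy)phenyl benzoate | CC(=O)c1c(OC(=O)c2ccccc2)cc(OCc2ccccc2)cc1OCc1ccccc1
F2 | step 3 | 3,5-bis(benzyloxy)-2-(bromoacetyl)phenyl benzoate | O=C(CBr)c1c(OC(=O)c2ccccc2)cc(OCc2ccccc2)cc1OCc1ccccc1
F3 | step 3 | {2-[2-(benzoyloxy)-4,6-bis(benzyloxy)phenyl]-2-oxoethyl}triphenylphosphonium bromide | [Br-].O=C(C[P+](c1ccccc1)(c1ccccc1)c1ccccc1)c1c(OC(=O)c2ccccc2)cc(OCc2ccccc2)cc1OCc1ccccc1
F4 | step 3 | 3,5-bis(benzyloxy)-2-[(triphenylphosphoranylidene)acetyl]phenyl benzoate | O=C(C=P(c1ccccc1)(c1ccccc1)c1ccccc1)c1c(OC(=O)c2ccccc2)cc(OCc2ccccc2)cc1OCc1ccccc1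
F5 | step 3 | 5,7-bis(benzyloxy)-2-phenyl-4H-chromen-4-one | O=c1cc(-c2ccccc2)oc2cc(OCc3ccccc3)cc(OCc3ccccc3)c12
F6 | step 3 | (2S,4S)-5,7-bis(benzyloxy)-2-phenylchroman-4-ol | O[C@H]1C[C@@H](c2ccccc2)Oc2cc(OCc3ccccc3)cc(OCc3ccccc3)c21
F7 | step 4 | (2S)-5,7-bis(benzyloxy)-8-iodo-2-phenylchroman-4-one | O=C1C[C@@H](c2ccccc2)Oc2c(I)c(OCc3ccccc3)cc(OCc3ccccc3)c21
F8 | step 4 | [2-(benzyloxy)benzyl]zinc bromide | Br[Zn]Cc1ccccc1OCc1ccccc1
F9 | step 11 | (2-methoxy-5-{2-methoxy-5-[2-methoxy-5-(2-methoxybenzyl)benzyl]benzyl}phenyl)methanol | COc1ccccc1Cc1ccc(OC)c(Cc2ccc(OC)c(Cc3ccc(OC)c(CO)c3)c2)c1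
F10 | step 11 | (2S)-5,7-dihydroxy-8-(2-hydroxybenzyl)-6-{2-methoxy-5-[2-methoxy-5-[2-methoxy-5-(2-methoxybenzyl)benzyl]benzyl]benzyl}-2-phenylchroman-4-one | O=C1C[C@@H](c2ccccc2)Oc2c(Cc3ccccc3O)c(O)c(Cc3cc(Cc4cc(Cc5cc(Cc6ccccc6OC)ccc5OC)ccc4OC)ccc3OC)c(O)c21
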